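At 3.00 h the spring flask and the midnight run held about the same target, 35% and 36%, yet the spring flask had used 60.0% of its starting material and the midnight run 40.0%. In the chain, the first carrier takes partner to give target and the second carrier, and the second carrier takes starting material to give by-product and the first carrier again. One starting material used therefore means one target made, and target can turn into its isomer, which nobody measured.

common to all: starting material 32 mM; initiator 2.9 mM
- spring: partner 25.6 mM; temperature 50 °C; the very flask that is asked about, followed so far
- midnight: partner 38 mM; temperature 35 °C; run made earlier
- flask: partner 25.6 mM; temperature 50 °C; time 10 h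

| run | time / h | target / % | starting material / % |
|---|---|---|---|
| spring | 1.33 | 22 | 58 |
| spring | 3.00 | 35 | 40 |
| spring | 4.00 | 34 | 33 |
| spring | 6.00 | 32 | 25 |
| spring | 8.00 | 27 | 19 |
| spring | 10.0 | 27 | 19 |
| midnight | 0.333 | 7 | 94 |
| midnight | 0.500 | 11 | 93 |
| midnight | 0.667 | 11 | 89 |
| midnight | 1.00 | 15 | 86 |
| midnight | 2.00 | 25 | 70 |
| midnight | 3.00 | 36 | 60 |
| midnight | 4.00 | 38 | 49 |

(scatter of a reading: 2 percentage points)

- in percentages every species weighs as the starting material in it: one ended chains A counts as two
- the volume of additions can be left aside
- steps thought possible: 2 first chain carrier -> ended chains A; 2 second chain carrier -> ended chains B; target <-> isomer of the product; starting material + initiating radical -> capped initiator + first chain carrier; partner + first chain carrier -> target + second chain carrier; starting material + second chain carrier -> by-product + first chain carrier; initiator -> 2 initiating radical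

- grey: change nothing and wait 5.0 h more
- green: at 10 h add partner, 100% of the amount charged, then wait 5.0 h
- red: at 10 h raise the temperature by 20 K, then wait 5.0 h
- blue: at 10 h take out 90% of the by-product then present, then wait 5.0 h

- target, in percent of the starting material first charged, at 10 h
- which option adds most target ("none" when 2 percentage points or less is all one gets) (grey / green / red / blue / none)
- target present, in percent of the starting material first charged, after grey
- target present, in percent of the starting material first charged, after blue

The spring flask at 10.0 h held 27% target with 81.0% of its starting material used, which gives 33.3%. I called this the target share, target present divided by starting material used. In the spring flask the readings at 8.00 h and 10.0 h were the same, so I took the share as a level between target and isomer. The loss there stood close to the partner charge, 80.0% of the starting material, so I took partner as the limiting reagent. The midnight run ended elsewhere: its share was still falling, from 90.0% at 3.00 h to 74.5% at 4.00 h, so it showed no level for the cooler flask.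

I therefore expected grey and blue to stay near 27%. Green should turn the remaining 19% of starting material into target at the same share, a gain of 6.3 percentage points. Red, with the amount used unchanged, had to lift the share above 41.7% to beat green, and I could not read its direction from these runs.

The forecast gave 27% at 10 h, 26% after grey and 26% after blue, and it chose green. Of red it said that it “shifts the isomer equilibrium by an unknown amount”.

At 10 h the flask held 28.8%. Grey gave 28.6% and blue 28.6%, while green added 7 points and red 20 points, so red was best.

    2 first chain carrier → ended chains A (k = 1.10 × 10⁹ M⁻¹ s⁻¹, Ea = 11.0 kJ mol⁻¹)
    2 second chain carrier → ended chains B (k = 2.00 × 10⁸ M⁻¹ s⁻¹, Ea = 9.00 kJ mol⁻¹)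
    target ⇌ isomer of the product (K = 1.80, k = 0.0100 min⁻¹, Ea = 90.0 kJ mol⁻¹, ΔH = −48.0 kJ mol⁻¹)
    starting material + initiating radical → capped initiator + first chain carrier (k = 2.90 × 10⁶ M⁻¹ s⁻¹, Ea = 27.0 kJ mol⁻¹)
    partner + first chain carrier → target + second chain carrier (k = 85000 M⁻¹ s⁻¹, Ea = 9.00 kJ mol⁻¹)
    starting material + second chain carrier → by-product + first chain carrier (k = 1.10 × 10⁵ M⁻¹ s⁻¹, Ea = 18.0 kJ mol⁻¹)
    initiator → 2 initiating radical (k = 6.00 × 10⁻⁵ min⁻¹, Ea = 120 kJ mol⁻¹)
    (constants at 50 °C)

Reckoned on the starting material used at 10.0 h, red took the share to 61.1%, about twice my reading and above the 41.7% it had to pass. The main reason the flask held so little target at 10 h was the step from target to its isomer, both ways: in the run without that step it held 79.4% instead of 28.8%. Part of the reason for the gain from red was the way back from isomer to target: with that reverse step taken away, red brought −1.8 points instead of 20 points. In the neighbour flask with 44 mM of partner, 0% of the starting material remained, so my share gave 33.3% target, and that flask held 35.7%.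

(Readings and results were computed for substances that don't exist.)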